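The plan opens ring A, the butyryl-bearing phloroglucinol, at the bond between the carbon that carries the butyryl group and the neighbouring hydroxyl-bearing carbon next to the bridge. The key step exploits the fact that the three ring A oxygens and the butyryl carbonyl are the enol form of a 3,5,7-trioxodecanoate: one Mg(OMe)2 Claisen condensation of C6 onto the C1 ester forms that bond, closes ring A and aromatises it. The precursor is an open-chain methyl triketo ester with a methyl branch at C4 and, at C2, the finished ring B attached through the bridging CH2 and kept as its trimethyl ether, which falls in the last step.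

Key step: step 9

Remark: the target is achiral; C2 and C4 of the open-chain intermediates are epimerisable and are carried as mixtures, and all 1,3-dicarbonyl compounds are drawn as keto tautomers.

Step 1
Reactants: 1 2,4,6-trimethoxytoluene; 2 propionyl chloride
Product: 3 1-(2,4,6-trimethoxy-3-methylphenyl)propan-1-one
Conditions: AlCl3 (1.1 equiv), CH2Cl2, 0 °C; ice-water
Reagents that add atoms: none
Why: Friedel–Crafts acylation at one of the two equivalent free positions of the strongly activated arene, after which the ketone slows a second acylation and the low temperature avoids cleavage of the flanking ethers.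

Step 2
Reactants: 3 1-(2,4,6-trimethoxy-3-methylphenyl)propan-1-one
Product: 4 2,4,6-trimethoxy-3-methyl-5-propanoylbenzaldehyde
Conditions: Cl2CHOMe, TiCl4, CH2Cl2, −20 → 0 °C; then H2O
Reagents that add atoms: dichloromethyl methyl ether, COC(Cl)Cl; water, O
Why: Rieche formylation at the only remaining ring position, which is ortho or para to all three methoxy groups and meta to the twisted ketone, with hydrolysis of the α-chloro ether on work-up releasing the aldehyde.

Step 3
Reactants: 4 2,4,6-trimethoxy-3-methyl-5-propanoylbenzaldehyde; 5 methyl 3-oxopentanoate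
Product: 6 methyl 3-oxo-2-[(2,4,6-trimethoxy-3-methyl-5-propanoylphenyl)methylidene]pentanoate (E/Z mixture)
Conditions: piperidine (cat.), AcOH (cat.), toluene, reflux, Dean–Stark
Reagents that add atoms: none
Why: Knoevenagel condensation at C2 of the keto ester, the only doubly activated methylene present, driven by azeotropic removal of water; the alkene geometry is irrelevant because the double bond is reduced next.

Step 4
Reactants: 6 methyl 3-oxo-2-[(2,4,6-trimethoxy-3-methyl-5-propanoylphenyl)methylidene]pentanoate
Product: 7 methyl 3-oxo-2-[(2,4,6-trimethoxy-3-methyl-5-propanoylphenyl)methyl]pentanoate (racemic)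
Conditions: H2 (1 atm), 10% Pd/C, EtOAc, rt
Reagents that add atoms: none
Why: Catalytic hydrogenation of the electron-poor trisubstituted alkene should be much faster than reduction of the hindered aryl ketone or the keto ester; the new C2 centre is racemic, epimerisable and erased in step 9.

Step 5
Reactants: 8 ethyl 3-oxohexanoate
Product: 9 ethyl 2-(2-propyl-1,3-dioxolan-2-yl)acetate
Conditions: HOCH2CH2OH, TsOH·H2O (cat.), toluene, reflux, Dean–Stark
Reagents that add atoms: ethylene glycol, OCCO
Why: Acid-catalysed ketalisation of the ketone of a β-keto ester with azeotropic removal of water, a standard protection that leaves the ester untouched.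

Step 6
Reactants: 9 ethyl 2-(2-propyl-1,3-dioxolan-2-yl)acetate
Product: 10 N-methoxy-N-methyl-2-(2-propyl-1,3-dioxolan-2-yl)acetamide
Conditions: MeNH(OMe)·HCl, i-PrMgCl, THF, −20 → 0 °C; aq. NH4Cl
Reagents that add atoms: N,O-dimethylhydroxylamine hydrochloride, CNOC.Cl
Why: Weinreb amide formation by aminolysis of the ester with the chloromagnesium amide made in the flask, fast enough at low temperature that enolisation and β-elimination of the ketal should not compete.

Step 7
Reactants: 7 methyl 3-oxo-2-[(2,4,6-trimethoxy-3-methyl-5-propanoylphenyl)methyl]pentanoate; 10 N-methoxy-N-methyl-2-(2-propyl-1,3-dioxolan-2-yl)acetamide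
Product: 12 methyl 4-methyl-3,5-dioxo-6-(2-propyl-1,3-dioxolan-2-yl)-2-[(2,4,6-trimethoxy-3-methyl-5-propanoylphenyl)methyl]hexanoate (mixture of diastereomers), via trilithium trienolate 11 (not isolated)
Conditions: LiN(i-Pr)2 (3.3 equiv), THF, −78 → 0 °C; then 10, −78 → 0 °C; aq. NH4Cl
Reagents that add atoms: none
Why: γ-Acylation of a β-keto ester dianion with a Weinreb amide, in which the aryl ketone is shielded in the flask as its lithium enolate, the least stabilised carbanion at C4 is the most nucleophilic site, and the chelated tetrahedral adduct survives until quench so that neither over-addition nor proton transfer from the product occurs; C2 and C4 form as epimerisable mixtures.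

Step 8
Reactants: 12 methyl 4-methyl-3,5-dioxo-6-(2-propyl-1,3-dioxolan-2-yl)-2-[(2,4,6-trimethoxy-3-methyl-5-propanoylphenyl)methyl]hexanoate
Product: 13 methyl 4-methyl-3,5,7-trioxo-2-[(2,4,6-trimethoxy-3-methyl-5-propanoylphenyl)methyl]decanoate (mixture of diastereomers and enol tautomers)
Conditions: 2 M aq. HCl, THF, rt
Reagents that add atoms: water, O
Why: Acid-catalysed hydrolysis of the dioxolane under dilute aqueous conditions, mild enough that the 1,3,5-triketone should not be dehydrated to a 4-pyranone, while the aryl methyl ethers and the methyl ester survive.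

Step 9
Reactants: 13 methyl 4-methyl-3,5,7-trioxo-2-[(2,4,6-trimethoxy-3-methyl-5-propanoylphenyl)methyl]decanoate
Product: 14 1-[3-[(3-butanoyl-2,4,6-trihydroxy-5-methylphenyl)methyl]-2,4,6-trimethoxy-5-methylphenyl]propan-1-one
Conditions: Mg(OMe)2 (4 equiv), MeOH, reflux, Ar; then 1 M HCl, 0 °C
Reagents that add atoms: none
Why: Mg(OMe)2 enolises the chain and the magnesium-chelated carbanion at C6, flanked by the C5 and C7 carbonyls, adds to the C1 ester carbonyl; loss of methoxide gives a 2-acylcyclohexane-1,3,5-trione whose three enolisations deliver the aromatic triol as its magnesium salt, which makes the sequence irreversible. The closest known reaction type is the Claisen (Dieckmann-type) cyclisation of 3,5,7-triketo esters, and of the 4-hydroxy-2-pyranones derived from them, to 2-acylphloroglucinols under Mg(OMe)2. Ring A closes by a 6-exo-trig acyl substitution that forms the C6–C1 bond. No stereocentre is created, and the epimeric C2 and C4 centres of 13 become sp2 on aromatisation. The step needs C-acylation by C6 to win over aldol addition of C2 to C7, lactonisation through the C5 enol oxygen and aldol attack of C8 on C3. The substrate secures this because the branch at C2 makes the aldol adduct a quaternary, non-aromatisable and reversible dead end, the pyranone is reopened by methoxide, C8 is only singly activated, and the inert trimethyl ether of ring B keeps the bridge from fragmenting under base.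

Step 10
Reactants: 14 1-[3-[(3-butanoyl-2,4,6-trihydroxy-5-methylphenyl)methyl]-2,4,6-trimethoxy-5-methylphenyl]propan-1-one
Product: 15 1-[3-[(2,4,6-trihydroxy-3-methyl-5-propanoylphenyl)methyl]-2,4,6-trihydroxy-5-methylphenyl]butan-1-one
Conditions: BBr3 (8 equiv), CH2Cl2, −78 → 0 °C; then H2O
Reagents that add atoms: none
Why: Lewis-acid cleavage of aryl methyl ethers, in which BBr3 coordinates each methoxy oxygen and bromide removes the methyl group by SN2, helped by chelation for the two ethers flanking the propionyl group, while the ring A phenols are held as borates until hydrolysis.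

Compound list
1 | 2,4,6-trimethoxytoluene | Cc1c(OC)cc(OC)cc1OC | starting material
2 | propionyl chloride | CCC(=O)Cl | starting material
3 | 1-(2,4,6-trimethoxy-3-methylphenyl)propan-1-one | CCC(=O)c1c(OC)cc(OC)c(C)c1OC | intermediate
4 | 2,4,6-trimethoxy-3-methyl-5-propanoylbenzaldehyde | CCC(=O)c1c(OC)c(C=O)c(OC)c(C)c1OC | intermediate
5 | methyl 3-oxopentanoate | CCC(=O)CC(=O)OC | starting material
6 | methyl 3-oxo-2-[(2,4,6-trimethoxy-3-methyl-5-propanoylphenyl)methylidene]pentanoate, E/Z mixture | CCC(=O)C(=Cc1c(OC)c(C)c(OC)c(C(=O)CC)c1OC)C(=O)OC | intermediate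
7 | methyl 3-oxo-2-[(2,4,6-trimethoxy-3-methyl-5-propanoylphenyl)methyl]pentanoate, racemic | CCC(=O)C(Cc1c(OC)c(C)c(OC)c(C(=O)CC)c1OC)C(=O)OC | intermediate
8 | ethyl 3-oxohexanoate | CCCC(=O)CC(=O)OCC | starting material
9 | ethyl 2-(2-propyl-1,3-dioxolan-2-yl)acetate | CCCC1(CC(=O)OCC)OCCO1 | intermediate
10 | N-methoxy-N-methyl-2-(2-propyl-1,3-dioxolan-2-yl)acetamide | CCCC1(CC(=O)N(C)OC)OCCO1 | intermediate
11 | trilithium trienolate of 7 (C2/C4 dienolate of the keto ester and enolate of the aryl ketone) | [Li+].[Li+].[Li+].CC=C([O-])C(Cc1c(OC)c(C)c(OC)c(C([O-])=CC)c1OC)=C([O-])OC | intermediate (not isolated)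
12 | methyl 4-methyl-3,5-dioxo-6-(2-propyl-1,3-dioxolan-2-yl)-2-[(2,4,6-trimethoxy-3-methyl-5-propanoylphenyl)methyl]hexanoate, mixture of diastereomers | CCCC1(CC(=O)C(C)C(=O)C(Cc2c(OC)c(C)c(OC)c(C(=O)CC)c2OC)C(=O)OC)OCCO1 | intermediate
13 | methyl 4-methyl-3,5,7-trioxo-2-[(2,4,6-trimethoxy-3-methyl-5-propanoylphenyl)methyl]decanoate, mixture of diastereomers and enol tautomers | CCCC(=O)CC(=O)C(C)C(=O)C(Cc1c(OC)c(C)c(OC)c(C(=O)CC)c1OC)C(=O)OC | intermediate (precursor of the key step)
14 | 1-[3-[(3-butanoyl-2,4,6-trihydroxy-5-methylphenyl)methyl]-2,4,6-trimethoxy-5-methylphenyl]propan-1-one | CCCC(=O)c1c(O)c(C)c(O)c(Cc2c(OC)c(C)c(OC)c(C(=O)CC)c2OC)c1O | intermediate (product of the key step)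
15 | 1-[3-[(2,4,6-trihydroxy-3-methyl-5-propanoylphenyl)methyl]-2,4,6-trihydroxy-5-methylphenyl]butan-1-one | CCCC(=O)c1c(O)c(C)c(O)c(Cc2c(O)c(C)c(O)c(C(=O)CC)c2O)c1O | target

Total step count: 10 (steps 5 and 6 are the side branch to amide 10).
Longest linear sequence: 8 steps (1, 2, 3, 4, 7, 8, 9, 10).

Steps most likely to fail

Step 9. The chain may fold in another mode (aldol closure, or lactonisation to a pyranone that does not reopen), or methoxide may cut it by retro-Claisen attack before the ring closes. The fallback sets out from 4 and comes back at 14; it brings ring A in as a ready arene and joins it by electrophilic substitution. Aldehyde 4 is reduced chemoselectively (NaBH4, MeOH, −20 °C, the hindered ketone being left) to 1-[3-(hydroxymethyl)-2,4,6-trimethoxy-5-methylphenyl]propan-1-one F1. Separately, commercial 2,4,6-trihydroxytoluene is monoacylated with butyryl chloride (AlCl3, CH2Cl2/nitrobenzene, 0 °C → rt) to 1-(2,4,6-trihydroxy-3-methylphenyl)butan-1-one F2. Acid-catalysed Friedel–Crafts benzylation (TsOH·H2O cat., 1,4-dioxane, rt) of the single free ring position of F2 by the trimethoxybenzyl cation from F1 should give 14. F1 cannot condense with itself because its ring is fully substituted.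

Step 7. Proton transfer may replace C–C bond formation: the trianion may deprotonate amide 10, whose ketal then opens by β-elimination, or the aryl ketone enolate may be acylated instead of C4. The fallback sets out from 5 and 10 and comes back at 12; it extends the chain before ring B is attached, so that no aryl ketone is present in the polyanion step. The dianion of 5 (NaH, then n-BuLi, THF, 0 °C) is acylated with 10 to give methyl 4-methyl-3,5-dioxo-6-(2-propyl-1,3-dioxolan-2-yl)hexanoate F3. Knoevenagel condensation of F3 with aldehyde 4 at C2, its only unsubstituted doubly activated methylene (piperidine/AcOH cat., EtOH, 50 °C), is run in the presence of Hantzsch ester. The alkylidene methyl 4-methyl-3,5-dioxo-6-(2-propyl-1,3-dioxolan-2-yl)-2-[(2,4,6-trimethoxy-3-methyl-5-propanoylphenyl)methylidene]hexanoate F4 is then reduced as it forms, before it can cyclise by oxa-Michael addition, and should give 12.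

Step 10. The hindered ether between the methyl group and the bridge may be cleaved incompletely, or the methylene bridge may be cut after ipso-protonation of an electron-rich ring by the HBr that forms. The fallback sets out from 14 and comes back at 15; it removes the ethers in two stages by two different mechanisms. BCl3 (CH2Cl2, −78 → 0 °C) should cleave only the two ethers chelated to the propionyl carbonyl and give 1-[3-[(4,6-dihydroxy-2-methoxy-3-methyl-5-propanoylphenyl)methyl]-2,4,6-trihydroxy-5-methylphenyl]butan-1-one F5. The last ether is then removed with the hard acid/soft nucleophile pair AlCl3/EtSH (CH2Cl2, 0 °C), in which the thiol takes up the methyl group, to give 15.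

Further compounds
F1 | step 9 | 1-[3-(hydroxymethyl)-2,4,6-trimethoxy-5-methylphenyl]propan-1-one | CCC(=O)c1c(OC)c(CO)c(OC)c(C)c1OC
F2 | step 9 | 1-(2,4,6-trihydroxy-3-methylphenyl)butan-1-one | CCCC(=O)c1c(O)cc(O)c(C)c1O
F3 | step 7 | methyl 4-methyl-3,5-dioxo-6-(2-propyl-1,3-dioxolan-2-yl)hexanoate | CCCC1(CC(=O)C(C)C(=O)CC(=O)OC)OCCO1
F4 | step 7 | methyl 4-methyl-3,5-dioxo-6-(2-propyl-1,3-dioxolan-2-yl)-2-[(2,4,6-trimethoxy-3-methyl-5-propanoylphenyl)methylidene]hexanoate | CCCC1(CC(=O)C(C)C(=O)C(=Cc2c(OC)c(C)c(OC)c(C(=O)CC)c2OC)C(=O)OC)OCCO1
F5 | step 10 | 1-[3-[(4,6-dihydroxy-2-methoxy-3-methyl-5-propanoylphenyl)methyl]-2,4,6-trihydroxy-5-methylphenyl]butan-1-one | CCCC(=O)c1c(O)c(C)c(O)c(Cc2c(OC)c(C)c(O)c(C(=O)CC)c2O)c1O
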